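## The problem

Compound 13 is a depside: two benzene rings joined only through an ester. The carboxyl of ring A (a 2,4-dihydroxy-6-methylbenzoyl unit) is bound to the C4 oxygen of ring B, a benzoic acid with a hydroxyl at C2 and an unbranched heptyl chain at C6. There is no stereocenter, so every selectivity question is one of position on ring B, where the carboxyl carbon has two different ortho neighbours and a para oxygen that must be told apart from the ortho one. The inter-ring ester is the weakest bond: hydroxide, alkoxides and unhindered amines cleave or transesterify it, so after it is formed it must not meet a strong nucleophile. The ortho-hydroxy acid of ring B loses CO2 readily on heating or in acid and the free phenols are easily oxidized, so the last step has to be neutral and run at room temperature. The enabling feature is that ring B is a 2,4,6-trihydroxybenzoic acid whose C6 oxygen is replaced by the seven-carbon chain. A symmetric trihydroxybenzoate therefore supplies O2 and O4 ready-made, its single para hydroxyl is distinct from the two chelated ortho hydroxyls and can take the ring A acyl group, and one ortho oxygen can become a leaving group that the neighbouring ester activates toward palladium. Because the chain is saturated and unbranched, it can enter as hept-1-yne and be reduced in the same hydrogenation that removes benzyl protecting groups.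

## Retrosynthesis

**13 from 12.** No skeletal bond is cut. The three phenols and the acid of 13 are traced back to benzyl ethers and a benzyl ester, and the first two chain carbons to a triple bond. Benzyl is preferred to methyl (Lewis-acid cleavage would endanger the depside) and to silyl (would not survive the later steps uniformly). The forward step must saturate the alkyne and cleave four benzyl groups with H2 at room temperature without touching the aryl ester.

**12 from 10 and 11.** The bond between ring B C6 and the first chain carbon is cut, leading to aryl triflate 10 and hept-1-yne 11. Coupling a heptyl metal instead needs a preformed organometallic and risks β-hydride elimination. Building the chain by olefination needs a formyl group ortho to the ester and more steps. Electrophilic alkylation of ring B has no regiocontrol. The alkyne is commercial and needs no activation. Precursor 10 already holds both rings, the depside ester and every oxygen. The forward reaction must insert palladium into the C–OTf bond and leave the aryl ester alone.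

**10 from 9, and 9 from 8.** These are functional-group changes: the triflate comes from a phenol and one benzyl ether from the other phenol. The two ortho hydroxyls of 8 are equivalent by symmetry, so only mono- against bis-functionalization matters. Benzylation is placed first because ether formation is self-limiting (the remaining hydroxyl becomes strongly chelated to the ester carbonyl). Triflation of the only hydroxyl left in 9 is then unambiguous.

**8 from 6 and 4 (through 7).** The acyl–oxygen bond of the depside is cut. Forming this ester early lets the ring A acyl group serve as the protecting group of O4, so no temporary group is spent on that oxygen. The ortho,ortho'-disubstituted aroyl group also makes the ester robust in the later steps. The forward acylation must choose the para hydroxyl of 6 over the two ortho hydroxyls.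

**6 from 5.** The benzyl ester is cut back to commercial 2,4,6-trihydroxybenzoic acid 5. The alkylation must touch only the carboxylate.

**4 from 3, 3 from 2, 2 from 1.** The ring A acid 4 is traced to aldehyde 3, its benzyl ethers to the diphenol 2, and the formyl group to orcinol 1. The carboxyl carbon is brought in as a formyl group because direct carboxylation of 1 is less regioselective and the free dihydroxy acid decarboxylates easily. The aldehyde is stable and benzylates cleanly.

## Roads not taken

**Alternative 1:** The cut runs through ring B itself. Heating benzyl dec-2-ynoate A1 with 1,1-dimethoxy-3-(trimethylsilyloxy)buta-1,3-diene A2 would form the ring B bonds C1–C2 and C5–C6. Loss of one acetal alkoxy group and desilylation would then give benzyl 6-heptyl-4-hydroxy-2-methoxybenzoate A3.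
- Merits: the polarization of the two partners places chain, carboxyl and both oxygens correctly in one step. The para hydroxyl of A3 is free for acylation with acid 4. No palladium and no differentiation of three phenols are needed.
- Weak points: a β-alkyl ynoate is a sluggish dienophile, and the prolonged heating it needs is hard on the sensitive ketene-acetal diene. The C2 oxygen emerges as a methyl ether, which must be cleaved by a Lewis acid at the end in the presence of the depside ester, beside a separate hydrogenolysis. A1 and A2 each need their own preparation.
- Comparison: in regiocontrol of ring B this road is better than the chosen plan, which spends steps 5 to 7 on telling three hydroxyls apart. Step count is similar. Against that, the chosen plan has a coupling on a well-behaved substrate class, a cheap symmetric starting material and a single neutral final deprotection.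

**Alternative 2:** The cut is the ring A bond C1–C6, made last on the depside oxygen. Under mild base, benzyl 6-heptyl-2-hydroxy-4-[(3,5,7-trioxooctanoyl)oxy]benzoate A4 would cyclize by aldol attack of its C2 methylene on the C7 ketone and dehydrate to benzyl 4-[(2,4-dihydroxy-6-methylbenzoyl)oxy]-6-heptyl-2-hydroxybenzoate A5.
- Merits: ring A appears with free hydroxyls and correct substitution, so it needs no protecting groups. A5 is one benzyl-ester hydrogenolysis from 13. The route mirrors the biosynthesis.
- Weak points: A4 is an aryl ester of a β-keto acid, and its ring B phenoxide is a good leaving group. The enolized chain can lactonize onto the ester carbonyl to a 4-hydroxy-2-pyranone or fragment through an acylketene; either path expels ring B. The aldol-against-lactonization partition is condition-dependent even for alkyl esters. A4 needs acylketene chemistry and a ring B phenol that already carries the chain, so the ring B problem remains.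
- Comparison: in protecting-group economy this road is clearly superior to the chosen plan, which introduces and removes four benzyl groups. The chosen plan sets against it standard operations on stable intermediates and a hindered depside ester that is never put at risk by the key step.

**Alternative 3:** The cut is the bond between the ester oxygen and ring B C4. Acid 4 and {3-(benzyloxy)-4-[(benzyloxy)carbonyl]-5-heptylphenyl}boronic acid A6 would couple under Cu(OTf)2 with a urea or pyridine ligand in air. The product would be benzyl 2-(benzyloxy)-4-{[2,4-bis(benzyloxy)-6-methylbenzoyl]oxy}-6-heptylbenzoate A7, one hydrogenolysis from 13.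
- Merits: no selective acylation of a polyphenol is needed, ring B needs no para oxygen in its starting material, and A7 already has the saturated chain.
- Weak points: copper-promoted O-arylation of carboxylic acids is much less general than that of phenols or amines. Acid 4 is flanked on both sides and its carboxylate is hindered. The boronic acid is normally used in excess and is partly lost by protodeboronation, oxidation and homocoupling, which is costly for an advanced fragment. A6 needs a multistep preparation that still has to install the heptyl chain.
- Comparison: this road is better in avoiding hydroxyl differentiation and alkyne reduction. The chosen plan makes the aryl ester by plain acylation, the most dependable way, and reserves the metal-catalysed step for the C–C bond where precedent is strong. Its overall step count is not higher.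

Key step: step 8

## Route

Step 1
Reactants: 1 orcinol (5-methylbenzene-1,3-diol)
Product: 2 2,4-dihydroxy-6-methylbenzaldehyde
Conditions: POCl3, DMF, 0 °C → rt; then ice–water
Reagents that add atoms: N,N-dimethylformamide, CN(C)C=O (formyl carbon); water, O (carbonyl oxygen)
Why: Vilsmeier–Haack formylation; the chloroiminium ion should attack the position para to one hydroxyl and ortho to the other in preference to the hindered position between the two hydroxyls, and aqueous hydrolysis of the aryl iminium salt gives the aldehyde.

Step 2
Reactants: 2 2,4-dihydroxy-6-methylbenzaldehyde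
Product: 3 2,4-bis(benzyloxy)-6-methylbenzaldehyde
Conditions: BnBr (2.3 equiv), K2CO3, DMF, 60 °C
Reagents that add atoms: benzyl bromide, BrCc1ccccc1
Why: Williamson ether synthesis; warming in DMF should also alkylate the chelated ortho hydroxyl, and the aldehyde has no enolizable hydrogen.

Step 3
Reactants: 3 2,4-bis(benzyloxy)-6-methylbenzaldehyde
Product: 4 2,4-bis(benzyloxy)-6-methylbenzoic acid
Conditions: NaClO2, NaH2PO4, 2-methylbut-2-ene, t-BuOH/THF/H2O, rt
Reagents that add atoms: sodium chlorite, [Na+].[O-]Cl=O
Why: Pinnick oxidation; chlorous acid adds to the aldehyde and fragments to the acid, while 2-methylbut-2-ene traps the hypochlorous acid before it can chlorinate the electron-rich ring, and the benzyl ethers are inert.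

Step 4
Reactants: 5 2,4,6-trihydroxybenzoic acid
Product: 6 benzyl 2,4,6-trihydroxybenzoate
Conditions: BnBr (1.05 equiv), KHCO3, DMF, rt
Reagents that add atoms: benzyl bromide, BrCc1ccccc1
Why: chemoselective alkylation of the carboxylate; hydrogencarbonate ionizes the strongly acidic chelated carboxyl but not the phenols, and room temperature avoids decarboxylation of the acid.

Step 5
Reactants: 4 2,4-bis(benzyloxy)-6-methylbenzoic acid; 6 benzyl 2,4,6-trihydroxybenzoate
Product: 8 benzyl 4-{[2,4-bis(benzyloxy)-6-methylbenzoyl]oxy}-2,6-dihydroxybenzoate, via acid chloride 7 (not isolated)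
Conditions: (COCl)2, DMF (cat.), CH2Cl2, 0 °C → rt, evaporate; then 6 (1.2 equiv), Et3N (1.1 equiv), DMAP (cat.), THF, −20 → 0 °C, slow addition of 7
Reagents that add atoms: oxalyl chloride, ClC(=O)C(=O)Cl (supplies the chlorine of 7 only; no atom of it remains in 8)
Why: acid chloride formation followed by base-mediated O-acylation of a phenol; the para hydroxyl of 6 is the most acidic and the only one neither chelated nor flanked by the ester, so with one equivalent of base it should be acylated first. The ortho,ortho'-disubstituted aroyl group then resists further acyl transfer.

Step 6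
Reactants: 8 benzyl 4-{[2,4-bis(benzyloxy)-6-methylbenzoyl]oxy}-2,6-dihydroxybenzoate
Product: 9 benzyl 2-(benzyloxy)-4-{[2,4-bis(benzyloxy)-6-methylbenzoyl]oxy}-6-hydroxybenzoate
Conditions: BnOH (1.1 equiv), PPh3, DIAD, THF, 0 °C → rt
Reagents that add atoms: benzyl alcohol, OCc1ccccc1
Why: Mitsunobu etherification of a phenol; the two ortho hydroxyls are equivalent, and after the first is alkylated the second is locked in a strong hydrogen bond to the ester carbonyl, so the reaction should stop at the monoether. The neutral conditions spare the depside ester.

Step 7
Reactants: 9 benzyl 2-(benzyloxy)-4-{[2,4-bis(benzyloxy)-6-methylbenzoyl]oxy}-6-hydroxybenzoate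
Product: 10 benzyl 2-(benzyloxy)-4-{[2,4-bis(benzyloxy)-6-methylbenzoyl]oxy}-6-{[(trifluoromethyl)sulfonyl]oxy}benzoate
Conditions: Tf2O, pyridine, CH2Cl2, −10 → 0 °C
Reagents that add atoms: trifluoromethanesulfonic anhydride, O=S(=O)(OS(=O)(=O)C(F)(F)F)C(F)(F)F
Why: O-sulfonylation of the single remaining, chelated phenol with Tf2O and pyridine, the standard way to triflate salicylate-type hydroxyls; pyridine is too weak a nucleophile to cleave the hindered depside ester.

Step 8
Reactants: 10 benzyl 2-(benzyloxy)-4-{[2,4-bis(benzyloxy)-6-methylbenzoyl]oxy}-6-{[(trifluoromethyl)sulfonyl]oxy}benzoate; 11 hept-1-yne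
Product: 12 benzyl 2-(benzyloxy)-4-{[2,4-bis(benzyloxy)-6-methylbenzoyl]oxy}-6-(hept-1-yn-1-yl)benzoate
Conditions: 11 (2 equiv), PdCl2(PPh3)2 (5 mol %), CuI (10 mol %), i-Pr2NEt (3 equiv), degassed DMF, 50 °C
Reagents that add atoms: none
Why: Sonogashira coupling. The divalent palladium precatalyst is reduced in the flask to zerovalent palladium, which inserts into the C6–O bond of the triflate; the ortho benzyloxycarbonyl group accelerates this insertion and the two ring oxygens, both meta to C6, do not retard it. The copper acetylide formed from 11, CuI (monovalent copper) and the amine transmetalates to palladium, and reductive elimination forms the bond from ring B C6 to the first chain carbon and returns zerovalent palladium. The closest known reaction type is the Sonogashira coupling of ortho-alkoxycarbonyl aryl triflates with terminal alkynes. No ring is closed and no stereocenter is formed. The step needs chemoselectivity for the triflate over the acyl–oxygen bond of the depside and the benzylic C–O bonds, which the far higher reactivity of an aryl triflate toward phosphine-ligated zerovalent palladium should secure. It also needs the depside to survive the base, which a hindered tertiary amine that cannot accept an acyl group and the doubly ortho-substituted aroyl group should ensure. Degassing and an excess of 11 limit oxidative dimerization of the alkyne, and the carboxyl stays masked as its benzyl ester so that it cannot add to the new triple bond.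

Step 9
Reactants: 12 benzyl 2-(benzyloxy)-4-{[2,4-bis(benzyloxy)-6-methylbenzoyl]oxy}-6-(hept-1-yn-1-yl)benzoate
Product: 13 4-[(2,4-dihydroxy-6-methylbenzoyl)oxy]-2-heptyl-6-hydroxybenzoic acid (CNP0227363.0)
Conditions: H2 (1 atm), 10% Pd/C, EtOAc, rt; filter and concentrate below 30 °C
Reagents that add atoms: none
Why: heterogeneous catalytic hydrogenation; the alkyne should be saturated first, then the three benzyl ethers and the benzyl ester are hydrogenolysed. The neutral, room-temperature conditions leave the aryl ester intact and do not provoke decarboxylation.

## Compound list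

1 | orcinol (5-methylbenzene-1,3-diol) | Cc1cc(O)cc(O)c1 | starting material
2 | 2,4-dihydroxy-6-methylbenzaldehyde | Cc1cc(O)cc(O)c1C=O | intermediate
3 | 2,4-bis(benzyloxy)-6-methylbenzaldehyde | Cc1cc(OCc2ccccc2)cc(OCc2ccccc2)c1C=O | intermediate
4 | 2,4-bis(benzyloxy)-6-methylbenzoic acid | Cc1cc(OCc2ccccc2)cc(OCc2ccccc2)c1C(=O)O | intermediate
5 | 2,4,6-trihydroxybenzoic acid | O=C(O)c1c(O)cc(O)cc1O | starting material
6 | benzyl 2,4,6-trihydroxybenzoate | O=C(OCc1ccccc1)c1c(O)cc(O)cc1O | intermediate
7 | 2,4-bis(benzyloxy)-6-methylbenzoyl chloride | Cc1cc(OCc2ccccc2)cc(OCc2ccccc2)c1C(Cl)=O | intermediate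
8 | benzyl 4-{[2,4-bis(benzyloxy)-6-methylbenzoyl]oxy}-2,6-dihydroxybenzoate | Cc1cc(OCc2ccccc2)cc(OCc2ccccc2)c1C(=O)Oc1cc(O)c(C(=O)OCc2ccccc2)c(O)c1 | intermediate
9 | benzyl 2-(benzyloxy)-4-{[2,4-bis(benzyloxy)-6-methylbenzoyl]oxy}-6-hydroxybenzoate | Cc1cc(OCc2ccccc2)cc(OCc2ccccc2)c1C(=O)Oc1cc(O)c(C(=O)OCc2ccccc2)c(OCc2ccccc2)c1 | intermediate
10 | benzyl 2-(benzyloxy)-4-{[2,4-bis(benzyloxy)-6-methylbenzoyl]oxy}-6-{[(trifluoromethyl)sulfonyl]oxy}benzoate | O=C(Oc1cc(OCc2ccccc2)c(C(=O)OCc2ccccc2)c(OS(=O)(=O)C(F)(F)F)c1)c1c(C)cc(OCc2ccccc2)cc1OCc1ccccc1 | intermediate
11 | hept-1-yne | CCCCCC#C | starting material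
12 | benzyl 2-(benzyloxy)-4-{[2,4-bis(benzyloxy)-6-methylbenzoyl]oxy}-6-(hept-1-yn-1-yl)benzoate | CCCCCC#Cc1cc(OC(=O)c2c(C)cc(OCc3ccccc3)cc2OCc2ccccc2)cc(OCc2ccccc2)c1C(=O)OCc1ccccc1 | intermediate
13 | 4-[(2,4-dihydroxy-6-methylbenzoyl)oxy]-2-heptyl-6-hydroxybenzoic acid | CCCCCCCc1cc(OC(=O)c2c(C)cc(O)cc2O)cc(O)c1C(=O)O | target

## Step count and risks

Total steps: 9. Longest linear sequence: 8 steps (1, 2, 3, 5, 6, 7, 8, 9 from orcinol); the ring B branch contributes step 4.

**Step 8 (key step).** The likeliest failures are slow oxidative addition at the carbon flanked by the ester, letting sulfur–oxygen cleavage of the triflate compete, copper-mediated oxidative dimerization of the alkyne, and slow erosion of the depside ester on long warming in amine. The fallback sets out from 10 and 11 and returns at 12. Hept-1-yne 11 would be lithiated with n-BuLi and quenched with Bu3SnCl to give tributyl(hept-1-yn-1-yl)stannane F1. F1 would then be coupled with 10 in a Stille reaction (Pd(PPh3)4, LiCl, 1,4-dioxane, 80 °C) to give 12. This variant uses neither copper nor amine.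

**Step 5.** The likeliest failure is loss of site selectivity, meaning acylation at an ortho hydroxyl or double acylation. The hindered acid chloride reacts slowly, and the preference for the para hydroxyl rests only on acidity and access. The fallback sets out from 6 and returns at 10, bypassing 8 and 9.
- TBSCl and imidazole (DMF, 0 °C) should silylate the para hydroxyl of 6 to give benzyl 4-{[tert-butyl(dimethyl)silyl]oxy}-2,6-dihydroxybenzoate F2. A small, cheap reagent makes the site-determining event easy to correct and recycle.
- Mitsunobu benzylation (BnOH, PPh3, DIAD) would give benzyl 2-(benzyloxy)-4-{[tert-butyl(dimethyl)silyl]oxy}-6-hydroxybenzoate F3.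
- Tf2O and pyridine would give benzyl 2-(benzyloxy)-4-{[tert-butyl(dimethyl)silyl]oxy}-6-{[(trifluoromethyl)sulfonyl]oxy}benzoate F4.
- TBAF buffered with AcOH (THF, 0 °C) would free benzyl 2-(benzyloxy)-4-hydroxy-6-{[(trifluoromethyl)sulfonyl]oxy}benzoate F5.
- The single hydroxyl of F5 would be acylated with acid chloride 7 (made from 4 as in step 5; Et3N, DMAP, CH2Cl2) to give 10. With only one hydroxyl present this acylation can be forced.

**Step 6.** The likeliest failure is poor control of the degree of alkylation, giving bis-ether together with unchanged diol in a mixture that is hard to separate. The fallback sets out from 8 and returns at 10, bypassing 9. One equivalent of Tf2O with pyridine at −40 °C should give benzyl 4-{[2,4-bis(benzyloxy)-6-methylbenzoyl]oxy}-2-hydroxy-6-{[(trifluoromethyl)sulfonyl]oxy}benzoate F6. The first triflate deactivates the ring and leaves a strongly chelated hydroxyl, which slows a second sulfonylation. That hydroxyl would then be benzylated under Mitsunobu conditions (BnOH, PPh3, DIAD, THF) to give 10.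

**Step 9.** The likeliest failure is stalling of alkyne saturation by catalyst poisons carried over from step 8 (copper, phosphine). The carboxylic acid freed by hydrogenolysis could then add to the remaining triple bond under palladium, and long exposure could also lead to decarboxylation. The fallback sets out from 12 and returns at 13. The alkyne alone would be saturated with H2 over 10% Pd/C in the presence of Ph2S, conditions under which benzyl ethers and esters persist. This gives benzyl 2-(benzyloxy)-4-{[2,4-bis(benzyloxy)-6-methylbenzoyl]oxy}-6-heptylbenzoate F7. The four benzyl groups would then be removed without hydrogen, by BCl3 with pentamethylbenzene as cation scavenger (CH2Cl2, −78 °C), to give 13.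

## Further compounds

F1 | step 8 | tributyl(hept-1-yn-1-yl)stannane | CCCCCC#C[Sn](CCCC)(CCCC)CCCC
F2 | step 5 | benzyl 4-{[tert-butyl(dimethyl)silyl]oxy}-2,6-dihydroxybenzoate | CC(C)(C)[Si](C)(C)Oc1cc(O)c(C(=O)OCc2ccccc2)c(O)c1
F3 | step 5 | benzyl 2-(benzyloxy)-4-{[tert-butyl(dimethyl)silyl]oxy}-6-hydroxybenzoate | CC(C)(C)[Si](C)(C)Oc1cc(O)c(C(=O)OCc2ccccc2)c(OCc2ccccc2)c1
F4 | step 5 | benzyl 2-(benzyloxy)-4-{[tert-butyl(dimethyl)silyl]oxy}-6-{[(trifluoromethyl)sulfonyl]oxy}benzoate | CC(C)(C)[Si](C)(C)Oc1cc(OCc2ccccc2)c(C(=O)OCc2ccccc2)c(OS(=O)(=O)C(F)(F)F)c1
F5 | step 5 | benzyl 2-(benzyloxy)-4-hydroxy-6-{[(trifluoromethyl)sulfonyl]oxy}benzoate | Oc1cc(OCc2ccccc2)c(C(=O)OCc2ccccc2)c(OS(=O)(=O)C(F)(F)F)c1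
F6 | step 6 | benzyl 4-{[2,4-bis(benzyloxy)-6-methylbenzoyl]oxy}-2-hydroxy-6-{[(trifluoromethyl)sulfonyl]oxy}benzoate | Cc1cc(OCc2ccccc2)cc(OCc2ccccc2)c1C(=O)Oc1cc(O)c(C(=O)OCc2ccccc2)c(OS(=O)(=O)C(F)(F)F)c1
F7 | step 9 | benzyl 2-(benzyloxy)-4-{[2,4-bis(benzyloxy)-6-methylbenzoyl]oxy}-6-heptylbenzoate | CCCCCCCc1cc(OC(=O)c2c(C)cc(OCc3ccccc3)cc2OCc2ccccc2)cc(OCc2ccccc2)c1C(=O)OCc1ccccc1
A1 | alternative 1 | benzyl dec-2-ynoate | CCCCCCCC#CC(=O)OCc1ccccc1
A2 | alternative 1 | 1,1-dimethoxy-3-(trimethylsilyloxy)buta-1,3-diene | COC(OC)=CC(=C)O[Si](C)(C)C
A3 | alternative 1 | benzyl 6-heptyl-4-hydroxy-2-methoxybenzoate | CCCCCCCc1cc(O)cc(OC)c1C(=O)OCc1ccccc1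
A4 | alternative 2 | benzyl 6-heptyl-2-hydroxy-4-[(3,5,7-trioxooctanoyl)oxy]benzoate | CCCCCCCc1cc(OC(=O)CC(=O)CC(=O)CC(C)=O)cc(O)c1C(=O)OCc1ccccc1
A5 | alternative 2 | benzyl 4-[(2,4-dihydroxy-6-methylbenzoyl)oxy]-6-heptyl-2-hydroxybenzoate | CCCCCCCc1cc(OC(=O)c2c(C)cc(O)cc2O)cc(O)c1C(=O)OCc1ccccc1
A6 | alternative 3 | {3-(benzyloxy)-4-[(benzyloxy)carbonyl]-5-heptylphenyl}boronic acid | CCCCCCCc1cc(B(O)O)cc(OCc2ccccc2)c1C(=O)OCc1ccccc1
A7 | alternative 3 | benzyl 2-(benzyloxy)-4-{[2,4-bis(benzyloxy)-6-methylbenzoyl]oxy}-6-heptylbenzoate | CCCCCCCc1cc(OC(=O)c2c(C)cc(OCc3ccccc3)cc2OCc2ccccc2)cc(OCc2ccccc2)c1C(=O)OCc1ccccc1
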